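**Retrosynthetic overview**

1. Locants used here: C1 (tigloyloxy CH), C2 (CH2), C3 (senecioyloxy CH), C4 (CMe2), C5 and C10 (cyclobutane CH), C6 (cyclobutane CH next to C7=O), C8=C9(CH3), C11 (cyclobutane C–CH3). The rings are the cyclobutane C5–C6–C11–C10, the enone ring C5–C6–C7–C8–C9–C10 and the seven-membered ring C4–C3–C2–C1–C11–C6–C5.
2. Late stage: the C7 ketone comes from allylic oxidation of a C8=C9 alkene. The two esters come from an Evans–Tishchenko reduction of a C1 ketone (3-senecioate, anti C1–OH) followed by tigloylation.
3. Key disconnection: C4–C5 and C10–C11 are made together in a Lewis-acid cascade from a monocyclic 2-methylcyclohexa-1,3-diene that carries, at C6, an (E)-silyl enol ether (C11=C1) and a (3R)-epoxide (C3–C4).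
4. Enabling feature: C4 and C11 each sit next to an oxygenated carbon (C3, C1), so C3–C4 can be an epoxide (tertiary electrophile) and C1=C11 an enol ether (nucleophile). C5 and C10 are neighbouring carbons of the diene C5=C10–C9(CH3)=C8, so C5 attacks first and C10 becomes an allyl-cation terminus, leaving C8=C9 in place.
5. Ring order: six-membered ring from (R)-carvone, then the seven-membered ring, then the cyclobutane (both in the key step). Stereocentres: C6 from carvone, C3 from Shi epoxidation, C5/C10/C11 in the cascade, C1 in the Evans–Tishchenko step.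

Key step: step 10

Remark: the D-fructose-derived Shi ketone is taken to give the (R)-epoxide at this trisubstituted alkene; its enantiomer would be used if the opposite sense were found.

**Route**

Step 1
Reactants: 1 (R)-carvone
Product: 2 allylic chloride (10-chlorocarvone)
Conditions: Ca(OCl)2, CO2 (dry ice), CH2Cl2/H2O, 0 °C
Reagents that add atoms: calcium hypochlorite, [Ca+2].[O-]Cl.[O-]Cl
Why: Ene-type allylic chlorination by HOCl attacks only the electron-rich 1,1-disubstituted alkene, shifts the double bond to the former methyl group, and leaves the enone and the stereocentre untouched.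

Step 2
Reactants: 2 allylic chloride
Product: 3 enal
Conditions: N-methylmorpholine N-oxide, NaI (cat.), MeCN, 40 °C
Reagents that add atoms: N-methylmorpholine N-oxide, C[N+]1([O-])CCOCC1
Why: Kornblum-type amine N-oxide oxidation: the allylic halide alkylates the N-oxide oxygen and the alkoxyammonium ion eliminates to the aldehyde; no stereocentre is involved.

Step 3
Reactants: 3 enal
Product: 4 homoallylic alcohol (both carbinol epimers)
Conditions: allylB(pin), CH2Cl2, rt; aqueous NaHCO3 work-up
Reagents that add atoms: allylboronic acid pinacol ester, C=CCB1OC(C)(C)C(C)(C)O1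
Why: Allylboration through a Zimmerman–Traxler transition state is specific for the aldehyde (the ring ketone should not react); the new carbinol centre is erased in step 6.

Step 4
Reactants: 4 homoallylic alcohol
Product: 5 prenyl-type alcohol
Conditions: 2-methylbut-2-ene (excess), second-generation Grubbs catalyst (5 mol %), CH2Cl2, 40 °C
Reagents that add atoms: 2-methylbut-2-ene, CC=C(C)C
Why: Olefin cross-metathesis: only the monosubstituted vinyl group should initiate, and exchange with 2-methylbut-2-ene caps it as the dimethyl-substituted alkene.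

Step 5
Reactants: 5 prenyl-type alcohol
Product: 6 epoxy alcohol
Conditions: D-fructose-derived Shi ketone (30 mol %), Oxone (2KHSO5·KHSO4·K2SO4), K2CO3, Bu4NHSO4, MeCN/(MeO)2CH2/aqueous borate buffer, 0 °C
Reagents that add atoms: potassium peroxymonosulfate (active part of Oxone), [K+].[O-]S(=O)(=O)OO
Why: Shi epoxidation: the chiral dioxirane attacks the most electron-rich (trisubstituted) alkene through a spiro transition state, so the catalyst alone sets the epoxide CH as (R); the 1,1-disubstituted and enone alkenes react more slowly.

Step 6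
Reactants: 6 epoxy alcohol
Product: 7 epoxy α-methylene ketone
Conditions: Dess–Martin periodinane, NaHCO3, CH2Cl2, 0 °C
Reagents that add atoms: none
Why: Dess–Martin oxidation under buffered, non-basic conditions should give the α-methylene ketone without opening the β,γ-epoxide; the carbinol epimers converge.

Step 7
Reactants: 7 epoxy α-methylene ketone
Product: 8 (E)-triethylsilyl enol ether
Conditions: Et3SiH (1.1 equiv), RhCl(PPh3)3 (2 mol %), benzene, 50 °C
Reagents that add atoms: triethylsilane, CC[SiH](CC)CC
Why: Rhodium-catalysed 1,4-hydrosilylation should take the unhindered exo-methylene enone before the β-substituted ring enone; hydride delivery through the s-cis enone gives the regiodefined (E)-enol ether (new methyl cis to OSi, ring carbon cis to C2), which also masks the ketone from base in step 8.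

Step 8
Reactants: 8 (E)-triethylsilyl enol ether
Product: 10 dienyl triflate, via lithium dienolate 9 (not isolated)
Conditions: LiN(i-Pr)2 (LDA), THF, −78 °C; then PhNTf2, −78 to 0 °C
Reagents that add atoms: N-phenylbis(trifluoromethanesulfonimide), O=S(=O)(N(c1ccccc1)S(=O)(=O)C(F)(F)F)C(F)(F)F
Why: Kinetic α′-deprotonation of the cyclohexenone gives the cross-conjugated dienolate, and O-triflation gives the 2-triflyloxy-1,3-diene; the adjacent stereocentre is not acidic and the enol ether and epoxide should survive LDA at −78 °C.

Step 9
Reactants: 10 dienyl triflate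
Product: 11 diene–enol ether–epoxide
Conditions: Bu3SnH, Pd(PPh3)4 (5 mol %), LiCl, THF, 50 °C
Reagents that add atoms: none
Why: Palladium-catalysed hydride reduction of an alkenyl triflate (oxidative addition, tin hydride transmetalation, reductive elimination) under neutral conditions should give the 2-methyl-1,3-diene with enol ether and epoxide intact.

Step 10
Reactants: 11 diene–enol ether–epoxide
Product: 13 tricyclic hydroxy ketone, via bicyclic allyl cation 12 (not isolated)
Conditions: MeAlCl2 (1.5 equiv), CH2Cl2, −94 to −78 °C; then aqueous NaHCO3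
Reagents that add atoms: none
Why: Proposed new method: MeAlCl2 ionises the epoxide at its tertiary carbon C4, which is attacked by the diene terminus C5 (endo-mode epoxide opening, the C5=C10 bond exocyclic to the new seven-membered ring) to give the allyl cation C10–C9–C8 of 12; the tethered enol ether then adds through C11 to C10 (4-exo-trig, enol double bond exocyclic to the cyclobutane), and the silyloxocarbenium ion loses Et3Si to chloride, leaving the C1 ketone and the C8=C9 alkene. The closest known reactions are epoxide-initiated cation–olefin polycyclisations terminated by silyl enol ethers under MeAlCl2 and, for the four-membered ring, the terpinyl-to-pinyl closure and stepwise Lewis-acid [2+2] reactions of enol silanes; closing a seven- and a four-membered ring in this way has no direct precedent. C3 keeps the epoxide configuration because its C–O bond is not broken; C5 is set cis to the C6 side chain because the five-atom tether should reach the diene on the face where C6 holds it; C10 and C11 are then fixed, since C11 can bond to C10 only on that face and the seven-membered ring holds C1 anti to the C7–C9 bridge. The step needs C4 to be taken by C5 and not by C11 or by a 1,2-hydride shift: C11-to-C4 would be a 5-endo closure joining two fully substituted carbons, and low temperature should suppress the Meinwald shift. It also needs C10 rather than C8 for the second bond: in the cycloheptene formed first the p-lobe of C11 should point at C10, the terminus attached to C5.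

Step 11
Reactants: 13 tricyclic hydroxy ketone
Product: 15 hydroxy senecioate, via prenal hemiacetal 14 (not isolated)
Conditions: 3-methylbut-2-enal (5 equiv), SmI2 (30 mol %), THF, −10 °C
Reagents that add atoms: 3-methylbut-2-enal, CC(C)=CC=O
Why: Evans–Tishchenko reduction: the C3 hydroxyl forms a hemiacetal with the aldehyde, and within a samarium chelate its hydride is delivered to the C1 ketone on the face of the C3 oxygen, which should give the trans (anti) C1 carbinol and leave the 3-methylbut-2-enoate on O3.

Step 12
Reactants: 15 hydroxy senecioate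
Product: 16 tiglate senecioate
Conditions: tiglic acid, 2,4,6-trichlorobenzoyl chloride, Et3N, THF, rt; then DMAP, toluene, 60 °C
Reagents that add atoms: tiglic acid, C/C=C(\C)C(=O)O
Why: Yamaguchi esterification: DMAP-catalysed acyl transfer from the mixed anhydride should acylate the hindered C1 alcohol; the trans-1,3 arrangement should block acyl migration from O3.

Step 13
Reactants: 16 tiglate senecioate
Product: 17 target
Conditions: CrO3, 3,5-dimethylpyrazole, CH2Cl2, −20 °C
Reagents that add atoms: chromium trioxide, O=[Cr](=O)=O
Why: Allylic oxidation with the CrO3–dimethylpyrazole complex should turn the ring CH2 (C7) next to the trisubstituted alkene into the enone, as α-pinene gives verbenone; the bridgehead allylic C–H and the electron-poor enoate alkenes should not react.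

**Compound list**

1 | (R)-(−)-carvone, (5R)-2-methyl-5-(prop-1-en-2-yl)cyclohex-2-en-1-one | O=C1C[C@H](C(C)=C)CC=C1C | starting material
2 | (5R)-5-(3-chloroprop-1-en-2-yl)-2-methylcyclohex-2-en-1-one | O=C1C[C@H](C(=C)CCl)CC=C1C | intermediate
3 | 2-[(1R)-4-methyl-5-oxocyclohex-3-en-1-yl]prop-2-enal | O=C1C[C@H](C(=C)C=O)CC=C1C | intermediate
4 | (5R)-5-(3-hydroxyhexa-1,5-dien-2-yl)-2-methylcyclohex-2-en-1-one, both carbinol epimers | O=C1C[C@H](C(=C)C(O)CC=C)CC=C1C | intermediate
5 | (5R)-5-(3-hydroxy-6-methylhepta-1,5-dien-2-yl)-2-methylcyclohex-2-en-1-one, both carbinol epimers | O=C1C[C@H](C(=C)C(O)CC=C(C)C)CC=C1C | intermediate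
6 | (5R)-5-{4-[(2R)-3,3-dimethyloxiran-2-yl]-3-hydroxybut-1-en-2-yl}-2-methylcyclohex-2-en-1-one, both carbinol epimers | O=C1C[C@H](C(=C)C(O)C[C@@H]2C(C)(C)O2)CC=C1C | intermediate
7 | (5R)-5-{4-[(2R)-3,3-dimethyloxiran-2-yl]-3-oxobut-1-en-2-yl}-2-methylcyclohex-2-en-1-one | O=C1C[C@H](C(=C)C(=O)C[C@@H]2C(C)(C)O2)CC=C1C | intermediate
8 | (5R)-5-{(2E)-4-[(2R)-3,3-dimethyloxiran-2-yl]-3-(triethylsilyloxy)but-2-en-2-yl}-2-methylcyclohex-2-en-1-one | O=C1C[C@H](/C(C)=C(/O[Si](CC)(CC)CC)C[C@@H]2C(C)(C)O2)CC=C1C | intermediate
9 | lithium (3R)-6-methyl-3-{(2E)-4-[(2R)-3,3-dimethyloxiran-2-yl]-3-(triethylsilyloxy)but-2-en-2-yl}cyclohexa-1,5-dien-1-olate | [Li+].[O-]C1=C[C@H](/C(C)=C(/O[Si](CC)(CC)CC)C[C@@H]2C(C)(C)O2)CC=C1C | intermediate (not isolated)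
10 | (3R)-6-methyl-3-{(2E)-4-[(2R)-3,3-dimethyloxiran-2-yl]-3-(triethylsilyloxy)but-2-en-2-yl}cyclohexa-1,5-dien-1-yl trifluoromethanesulfonate | O=S(=O)(OC1=C[C@H](/C(C)=C(/O[Si](CC)(CC)CC)C[C@@H]2C(C)(C)O2)CC=C1C)C(F)(F)F | intermediate
11 | (5R)-2-methyl-5-{(2E)-4-[(2R)-3,3-dimethyloxiran-2-yl]-3-(triethylsilyloxy)but-2-en-2-yl}cyclohexa-1,3-diene | C1=C[C@H](/C(C)=C(/O[Si](CC)(CC)CC)C[C@@H]2C(C)(C)O2)CC=C1C | intermediate
12 | cis-fused bicyclo[5.4.0] allyl cation (C10–C9–C8), C4–C5 bond made, O3 bound as aluminate, enol ether intact | CC1=C(O[Si](CC)(CC)CC)C[C@@H](O[Al-](C)(Cl)Cl)C(C)(C)[C@H]2[CH+]C(C)=CC[C@@H]12 | intermediate (not isolated)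
13 | tricyclic hydroxy ketone: target skeleton with C1 ketone, (3R)-hydroxyl, C7 methylene, C8=C9 alkene; C5, C6, C10, C11 as in the target | O=C1C[C@@H](O)C(C)(C)[C@@H]2[C@H]3CC=C(C)[C@@H]2[C@]31C | intermediate
14 | hemiacetal of 13 at O3 with 3-methylbut-2-enal (hemiacetal carbon unassigned) | O=C1C[C@@H](OC(O)C=C(C)C)C(C)(C)[C@@H]2[C@H]3CC=C(C)[C@@H]2[C@]31C | intermediate (not isolated)
15 | (1R)-hydroxy (3R)-(3-methylbut-2-enoate), C1–O and C3–O trans, C7 methylene | O[C@@H]1C[C@@H](OC(=O)C=C(C)C)C(C)(C)[C@@H]2[C@H]3CC=C(C)[C@@H]2[C@]31C | intermediate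
16 | (1R)-tiglate (3R)-(3-methylbut-2-enoate), C7 methylene | C/C=C(\C)C(=O)O[C@@H]1C[C@@H](OC(=O)C=C(C)C)C(C)(C)[C@@H]2[C@H]3CC=C(C)[C@@H]2[C@]31C | intermediate
17 | CNP0277258.1 | C/C=C(\C)C(=O)O[C@@H]1C[C@@H](OC(=O)C=C(C)C)C(C)(C)[C@@H]2[C@H]3C(=O)C=C(C)[C@@H]2[C@]31C | target

Total step count: 13. Longest linear sequence: 13 steps (from 1).

**Steps most likely to fail**

Step 10 (proposed new method). The cascade may stop after the first ring closure (the allyl cation lost by elimination or chloride capture). The opened epoxide may undergo a 1,2-hydride shift before the diene engages. The enol ether may also close on the wrong allyl terminus. The fallback makes the two bonds one after the other with known reaction types on the carvone enone; it sets out from 8 and comes back at 13. Kinetic enolisation (LiN(i-Pr)2, then Me3SiCl) would give the ring trimethylsilyl dienol ether F1. BF3·OEt2 in CH2Cl2 at −78 °C would then effect a Mukaiyama-type intramolecular alkylation of this enol silane by the tertiary epoxide carbon (C4–C5, cis fusion enforced by the tether), returning the ring enone in the bicyclic hydroxy enone F2. 1,2-Reduction with i-Bu2AlH should give the allylic alcohol F3, hydride arriving anti to the neighbouring quaternary carbon. MsCl, 2,4,6-collidine and LiCl in DMF should convert only the allylic hydroxyl, with inversion, into the allylic chloride F4. MeLi (2.2 equiv) would deprotonate O3 and release the regiodefined lithium enolate from the triethylsilyl enol ether; intramolecular C-alkylation of the allylic chloride (a reaction type long used to close bicyclo[3.1.1]heptanes) would then form C10–C11 and give 13.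

Step 11. Hydride transfer to a ketone flanked by a quaternary carbon may be slow, and the unsaturated aldehyde may be consumed by the samarium reagent. The fallback separates reduction and acylation; it sets out from 13 and comes back at 16. Directed reduction with Me4NBH(OAc)3 in MeCN/AcOH (Evans–Saksena) should give the anti-diol F5. One equivalent of the Yamaguchi mixed anhydride of tiglic acid should acylate the less encumbered C1 hydroxyl (its neighbour C11 is tied back in the cyclobutane, whereas C3 sits next to the gem-dimethyl carbon) to give the mono-tiglate F6. Steglich esterification of the C3 hydroxyl with 3-methylbut-2-enoic acid (DCC, DMAP) would then give 16.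

Step 7. The hydrosilylation may not discriminate between the two enones, or the β,γ-epoxy ketone may not survive. The fallback removes the ring enone before the chain ketone exists; it sets out from 6 and comes back at 11. Silylation (Et3SiCl, imidazole) would give the triethylsilyl ether F7. Kinetic triflation (LiN(i-Pr)2, PhNTf2) would give the dienyl triflate F8, and reduction (Bu3SnH, Pd(PPh3)4, LiCl) the diene silyl ether F9. Bu4NF would free the dienyl alcohol F10, and MnO2 or Dess–Martin periodinane would give the α-methylene ketone F11, now the only enone. Hydrosilylation as in step 7 (Et3SiH, RhCl(PPh3)3) would then give 11.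

**Further compounds**

F1 | step 10 | ring trimethylsilyl dienol ether of 8 | C[Si](C)(C)OC1=C[C@H](/C(C)=C(/O[Si](CC)(CC)CC)C[C@@H]2C(C)(C)O2)CC=C1C
F2 | step 10 | cis-fused bicyclic hydroxy enone (C4–C5 made, ring enone, triethylsilyl enol ether kept) | CC1=C(O[Si](CC)(CC)CC)C[C@@H](O)C(C)(C)[C@H]2C(=O)C(C)=CC[C@@H]12
F3 | step 10 | allylic alcohol from F2 (C10–OH cis to C4) | CC1=C(O[Si](CC)(CC)CC)C[C@@H](O)C(C)(C)[C@H]2[C@@H](O)C(C)=CC[C@@H]12
F4 | step 10 | allylic chloride (C10–Cl trans to C4) | CC1=C(O[Si](CC)(CC)CC)C[C@@H](O)C(C)(C)[C@H]2[C@H](Cl)C(C)=CC[C@@H]12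
F5 | step 11 | anti-1,3-diol (1R,3R), C7 methylene | O[C@@H]1C[C@@H](O)C(C)(C)[C@@H]2[C@H]3CC=C(C)[C@@H]2[C@]31C
F6 | step 11 | 1-tiglate of F5 with free C3 hydroxyl | C/C=C(\C)C(=O)O[C@@H]1C[C@@H](O)C(C)(C)[C@@H]2[C@H]3CC=C(C)[C@@H]2[C@]31C
F7 | step 7 | triethylsilyl ether of 6 | O=C1C[C@H](C(=C)C(O[Si](CC)(CC)CC)C[C@@H]2C(C)(C)O2)CC=C1C
F8 | step 7 | dienyl triflate of F7 | O=S(=O)(OC1=C[C@H](C(=C)C(O[Si](CC)(CC)CC)C[C@@H]2C(C)(C)O2)CC=C1C)C(F)(F)F
F9 | step 7 | diene silyl ether | C1=C[C@H](C(=C)C(O[Si](CC)(CC)CC)C[C@@H]2C(C)(C)O2)CC=C1C
F10 | step 7 | dienyl alcohol | C1=C[C@H](C(=C)C(O)C[C@@H]2C(C)(C)O2)CC=C1C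
F11 | step 7 | α-methylene ketone with ring diene | C1=C[C@H](C(=C)C(=O)C[C@@H]2C(C)(C)O2)CC=C1C
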